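**Plan**
- Retrosynthesis: the H/isopropenyl pair on ring C-4 goes back to a tertiary allylic alcohol and then to a cyclopentanone (isopropenyl–C bond cut). The two ring bonds CH2–CH(Ar) and CH2–CMe2 are then cut together, giving an isobutenyl arene and a 2-oxyallyl C3 unit. The alkene goes back to an aldehyde and the formyl group to 2,4,6-trihydroxybenzophenone.
- Forward: formylation, MOM protection and Wittig olefination; one (3+2) event builds the cyclopentane (the only ring made) as a 4-aryl-3,3-dimethylcyclopentanone; then deprotection, isopropenyl addition and a directed ionic hydrogenation.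
- Enabling feature: the exocyclic CH=CMe2 bond is conjugated to the 2,4,6-trioxygenated benzene ring and acts as a vinylogous enol ether. Its CMe2 carbon is nucleophilic, and alkylation there leaves a cation on ArCH stabilised by the two ortho oxygens and the para oxygen, which the other terminus of the C3 unit captures.
- Stereochemistry: the aryl-bearing carbon (R) comes from a chiral counter-anion in the cycloaddition. The isopropenyl-bearing carbon (R) comes from hydride passed from a hydrosilyl ether on an ortho phenol oxygen to the arene face of a planar allyl cation, which puts H cis and isopropenyl trans to the arene.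

Key step: step 5

Assumption: the sense of induction by the chiral counter-anion in step 5 cannot be predicted with certainty; the catalyst antipode that gives the (R)-ketone is used. Compounds 1, 5, 8 and 13 (as a THF solution) are taken as commercial.

Step 1
Reactants: 1 2,4,6-trihydroxybenzophenone
Product: 3 3-benzoyl-2,4,6-trihydroxybenzaldehyde, via aryl iminium chloride 2 (not isolated)
Conditions: POCl3, DMF, EtOAc, 0 °C to rt; then H2O, 60 °C
Reagents that add atoms: N,N-dimethylformamide CN(C)C=O; water O
Why: Vilsmeier–Haack formylation; the two free ring positions of the phloroglucinol are equivalent and strongly activated, so the chloroiminium ion should attack carbon once and hydrolysis should give the aldehyde.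

Step 2
Reactants: 3 3-benzoyl-2,4,6-trihydroxybenzaldehyde
Product: 4 3-benzoyl-2,4,6-tris(methoxymethoxy)benzaldehyde
Conditions: NaH, MOMCl, DMF, 0 °C to rt
Reagents that add atoms: chloromethyl methyl ether COCCl
Why: O-alkylation of the three sodium phenoxides by the hard electrophile MOMCl (Williamson type) removes every O–H and nucleophilic phenol oxygen before the ylide and cationic steps.

Step 3
Reactants: 4 3-benzoyl-2,4,6-tris(methoxymethoxy)benzaldehyde; 5 isopropyltriphenylphosphonium iodide
Product: 7 [2,4,6-tris(methoxymethoxy)-3-(2-methylprop-1-en-1-yl)phenyl](phenyl)methanone, via isopropylidene ylide 6 (not isolated)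
Conditions: 5, n-BuLi, THF, 0 °C; then 4, −78 °C to rt
Reagents that add atoms: none
Why: Wittig olefination; the non-stabilised ylide should react with the aldehyde and not with the hindered diaryl ketone, and the two identical methyl groups leave no E/Z question.

Step 4
Reactants: 8 2-methoxypropene
Product: 9 3-bromo-2-methoxyprop-1-ene (2-methoxyallyl bromide)
Conditions: NBS, K2CO3 (cat.), pentane, 0 °C; distilled and used fresh
Reagents that add atoms: N-bromosuccinimide O=C1CCC(=O)N1Br
Why: electrophilic bromination of the enol ether by NBS followed by loss of a methyl proton from the oxocarbenium ion should give the allylic bromide.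

Step 5
Reactants: 7 [2,4,6-tris(methoxymethoxy)-3-(2-methylprop-1-en-1-yl)phenyl](phenyl)methanone; 9 3-bromo-2-methoxyprop-1-ene
Product: 11 (4R)-4-[3-benzoyl-2,4,6-tris(methoxymethoxy)phenyl]-3,3-dimethylcyclopentan-1-one, via methyl enol ether 10 (not isolated)
Conditions: 9 (1.5 equiv), Ag2CO3 (1 equiv), IDPi (chiral imidodiphosphorimidate acid, 5 mol %; antipode chosen for the (R)-ketone), 4 Å MS, toluene/CH2Cl2, −40 °C, dark; then aq. oxalic acid, THF, 0 °C
Reagents that add atoms: water O
Why: Proposed new method: silver(I) paired with the chiral imidodiphosphorimidate anion abstracts bromide from 9 to give the 2-methoxyallyl cation as a chiral ion pair; the isobutenyl C=C of 7 attacks one CH2 terminus with its CMe2 carbon (or with its CH carbon if the twisted arene makes it behave as a plain trisubstituted alkene), the cation left on the other alkene carbon is captured by the CH2 carbon of the new enol ether, and both orders give the same cyclopentane. Proton loss then gives 10 and returns the acid, which insoluble Ag2CO3 converts back into the silver salt, so that ionisation should occur only through the chiral salt. The closest known reaction types are the (3+2) cycloaddition of oxyallyl and 2-alkoxyallyl cations with styrenes, counter-anion-controlled oxyallyl (4+3) cycloadditions and silver-mediated chiral-anion phase-transfer ionisation of alkyl halides. The five-membered ring is closed by C-attack of the enol ether on the benzylic (or tertiary) cation, a stepwise cation–olefin closure of 5-endo type as in the known oxyallyl (3+2) reaction. The one new stereocentre, the aryl-bearing ring carbon, is set in that C–C bond formation inside the ion pair and is controlled by the confined chiral anion. The step needs attack on the alkene in preference to the one free aromatic C–H and C- in preference to O-closure: the benzoyl group and full O-protection lower the ring nucleophilicity, the alkylated CMe2 carbon has no proton to lose so the benzylic cation can only cyclise, and O-closure can revert by re-ionisation whereas C-closure cannot.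

Step 6
Reactants: 11 (4R)-4-[3-benzoyl-2,4,6-tris(methoxymethoxy)phenyl]-3,3-dimethylcyclopentan-1-one
Product: 12 (4R)-4-(3-benzoyl-2,4,6-trihydroxyphenyl)-3,3-dimethylcyclopentan-1-one
Conditions: HCl (2 M), MeOH/H2O, 45 °C
Reagents that add atoms: none
Why: acid-catalysed transacetalisation of the three MOM ethers to dimethoxymethane, done while the molecule still has no acid-labile alkene or tertiary allylic alcohol.

Step 7
Reactants: 12 (4R)-4-(3-benzoyl-2,4,6-trihydroxyphenyl)-3,3-dimethylcyclopentan-1-one; 13 isopropenylmagnesium bromide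
Product: 14 (1S,4R)-4-(3-benzoyl-2,4,6-trihydroxyphenyl)-3,3-dimethyl-1-(prop-1-en-2-yl)cyclopentan-1-ol
Conditions: 13 (5 equiv), LaCl3·2LiCl, THF, −20 to 0 °C; aq. NH4Cl
Reagents that add atoms: none
Why: Grignard 1,2-addition to the cyclopentanone after the first three equivalents deprotonate the phenols, which turns the benzophenone into an unreactive vinylogous carboxylate; addition should occur mainly anti to the aryl group, and the C-1 epimer is carried on because step 8 passes through a planar cation.

Step 8
Reactants: 14 (1S,4R)-4-(3-benzoyl-2,4,6-trihydroxyphenyl)-3,3-dimethyl-1-(prop-1-en-2-yl)cyclopentan-1-ol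
Product: 17 {3-[(1R,4R)-2,2-dimethyl-4-(prop-1-en-2-yl)cyclopentyl]-2,4,6-trihydroxyphenyl}(phenyl)methanone (CNP0143418.1), via hydrosilyl ether 15 (not isolated), via silanol ether 16 (not isolated)
Conditions: iPr2SiHCl (1.05 equiv), Et3N, CH2Cl2, −40 °C; filter, concentrate; CSA (10 mol %), CH2Cl2, −20 °C; then aq. NaHCO3, MeOH
Reagents that add atoms: none
Why: Proposed new method: the most acidic phenol (para to the benzoyl group, ortho to the cyclopentyl carbon) should be silylated selectively, acid ionises the tertiary allylic alcohol to the planar ring/isopropenyl allyl cation, and the O–Si–H group, held over the ring face that carries the arene, passes hydride to the ring terminus through an eight-membered transition state, so that H enters cis to the aryl group and isopropenyl ends trans; the nearer, more positively charged ring carbon is reduced and not the distal CH2, which leaves the 1,1-disubstituted alkene; the silylium ion takes up the water released (15 to 16 is an isomerisation) and hydrolysis frees the phenol; the closest known reaction types are tethered hydrosilyl-ether (intramolecular) ionic hydrogenation of benzylic cations and intramolecular hydrosilylation of β-hydroxy ketones.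

**Compound list**
1 | 2,4,6-trihydroxybenzophenone | O=C(c1ccccc1)c1c(O)cc(O)cc1O | starting material
2 | [(3-benzoyl-2,4,6-trihydroxyphenyl)methylidene]dimethylammonium chloride (not isolated) | C[N+](C)=Cc1c(O)cc(O)c(C(=O)c2ccccc2)c1O.[Cl-] | intermediate
3 | 3-benzoyl-2,4,6-trihydroxybenzaldehyde | O=Cc1c(O)cc(O)c(C(=O)c2ccccc2)c1O | intermediate
4 | 3-benzoyl-2,4,6-tris(methoxymethoxy)benzaldehyde | O=Cc1c(OCOC)cc(OCOC)c(C(=O)c2ccccc2)c1OCOC | intermediate
5 | isopropyltriphenylphosphonium iodide | CC(C)[P+](c1ccccc1)(c1ccccc1)c1ccccc1.[I-] | starting material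
6 | isopropylidenetriphenylphosphorane (not isolated) | CC(C)=P(c1ccccc1)(c1ccccc1)c1ccccc1 | intermediate
7 | [2,4,6-tris(methoxymethoxy)-3-(2-methylprop-1-en-1-yl)phenyl](phenyl)methanone | CC(C)=Cc1c(OCOC)cc(OCOC)c(C(=O)c2ccccc2)c1OCOC | intermediate
8 | 2-methoxypropene | COC(C)=C | starting material
9 | 3-bromo-2-methoxyprop-1-ene (2-methoxyallyl bromide) | COC(=C)CBr | intermediate
10 | {3-[(1R)-3-methoxy-5,5-dimethylcyclopent-2-en-1-yl]-2,4,6-tris(methoxymethoxy)phenyl}(phenyl)methanone (methyl enol ether of 11; one of two double-bond isomers shown; not isolated) | COC1=C[C@@H](c2c(OCOC)cc(OCOC)c(C(=O)c3ccccc3)c2OCOC)C(C)(C)C1 | intermediate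
11 | (4R)-4-[3-benzoyl-2,4,6-tris(methoxymethoxy)phenyl]-3,3-dimethylcyclopentan-1-one | O=C1C[C@@H](c2c(OCOC)cc(OCOC)c(C(=O)c3ccccc3)c2OCOC)C(C)(C)C1 | intermediate
12 | (4R)-4-(3-benzoyl-2,4,6-trihydroxyphenyl)-3,3-dimethylcyclopentan-1-one | O=C1C[C@@H](c2c(O)cc(O)c(C(=O)c3ccccc3)c2O)C(C)(C)C1 | intermediate
13 | isopropenylmagnesium bromide | C=C(C)[Mg]Br | starting material
14 | (1S,4R)-4-(3-benzoyl-2,4,6-trihydroxyphenyl)-3,3-dimethyl-1-(prop-1-en-2-yl)cyclopentan-1-ol (hydroxyl cis to the aryl group; the C-1 epimer may accompany it) | C=C(C)[C@]1(O)C[C@@H](c2c(O)cc(O)c(C(=O)c3ccccc3)c2O)C(C)(C)C1 | intermediate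
15 | (1S,4R)-4-[3-benzoyl-6-(diisopropylsilyloxy)-2,4-dihydroxyphenyl]-3,3-dimethyl-1-(prop-1-en-2-yl)cyclopentan-1-ol (not isolated) | C=C(C)[C@]1(O)C[C@@H](c2c(O[SiH](C(C)C)C(C)C)cc(O)c(C(=O)c3ccccc3)c2O)C(C)(C)C1 | intermediate
16 | {3-[(1R,4R)-2,2-dimethyl-4-(prop-1-en-2-yl)cyclopentyl]-2,6-dihydroxy-4-[hydroxy(diisopropyl)silyloxy]phenyl}(phenyl)methanone (not isolated) | C=C(C)[C@@H]1C[C@@H](c2c(O[Si](O)(C(C)C)C(C)C)cc(O)c(C(=O)c3ccccc3)c2O)C(C)(C)C1 | intermediate
17 | {3-[(1R,4R)-2,2-dimethyl-4-(prop-1-en-2-yl)cyclopentyl]-2,4,6-trihydroxyphenyl}(phenyl)methanone (CNP0143418.1) | C=C(C)[C@@H]1C[C@@H](c2c(O)cc(O)c(C(=O)c3ccccc3)c2O)C(C)(C)C1 | target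

Total step count: 8. Longest linear sequence: 7 (steps 1, 2, 3, 5, 6, 7, 8); step 4 is a one-step branch.

**Steps most likely to fail**

1. Step 5 (proposed new method). The allyl cation may attack the remaining aromatic C–H instead of the alkene, the open cation may lose a proton (ene-type outcome) instead of closing, or facial discrimination within the ion pair may be weak. The fallback uses known chemistry and makes the aryl–ring bond by conjugate addition instead. It sets out from 1: bromination with NBS should give 3-bromo-2,4,6-trihydroxybenzophenone F1; MOMCl/NaH should give [3-bromo-2,4,6-tris(methoxymethoxy)phenyl](phenyl)methanone F2; Miyaura borylation (B2pin2, Pd/SPhos, KOAc) should give the pinacol boronate [2,4,6-tris(methoxymethoxy)-3-(4,4,5,5-tetramethyl-1,3,2-dioxaborolan-2-yl)phenyl](phenyl)methanone F3; rhodium/BINAP-catalysed Hayashi–Miyaura 1,4-addition of F3 to commercial 4,4-dimethylcyclopent-2-en-1-one then returns to the route at 11.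

2. Step 8 (proposed new method). The tether may be lost by hydrolysis, or the cation may be trapped by the neighbouring phenol as a bridged ether before hydride transfer; undirected reduction, elimination to dienes or acid-induced alkene migration would follow. The fallback uses known chemistry and sets out from 11. NaBH4 (which should reduce the cyclopentanone faster than the hindered diaryl ketone) should give the cyclopentanol [3-(4-hydroxy-2,2-dimethylcyclopentyl)-2,4,6-tris(methoxymethoxy)phenyl](phenyl)methanone F4 as an epimer mixture. Appel bromination should give the bromide [3-(4-bromo-2,2-dimethylcyclopentyl)-2,4,6-tris(methoxymethoxy)phenyl](phenyl)methanone F5. Nickel-catalysed reductive cross-electrophile coupling with 2-bromopropene (NiBr2·glyme, 4,4′-di-tert-butyl-2,2′-bipyridine, Zn, DMA) forms the C–C bond at a planar radical and should favour the face away from the arene, giving after separation {3-[(1R,4R)-2,2-dimethyl-4-(prop-1-en-2-yl)cyclopentyl]-2,4,6-tris(methoxymethoxy)phenyl}(phenyl)methanone F6. HCl/MeOH then returns to the route at 17.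

3. Step 7. Addition may stay incomplete because the magnesium triphenoxide precipitates and the ketone is enolised instead of attacked. The fallback replaces the polyanion by a protecting-group approach and sets out from 12: TBSCl/imidazole should give (4R)-4-[3-benzoyl-2,4,6-tris(tert-butyldimethylsilyloxy)phenyl]-3,3-dimethylcyclopentan-1-one F7; isopropenylmagnesium bromide/CeCl3 at −78 °C should give the tertiary alcohol (1S,4R)-4-[3-benzoyl-2,4,6-tris(tert-butyldimethylsilyloxy)phenyl]-3,3-dimethyl-1-(prop-1-en-2-yl)cyclopentan-1-ol F8; TBAF then returns to the route at 14.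

**Further compounds**
F1 | step 5 | 3-bromo-2,4,6-trihydroxybenzophenone | O=C(c1ccccc1)c1c(O)cc(O)c(Br)c1O
F2 | step 5 | [3-bromo-2,4,6-tris(methoxymethoxy)phenyl](phenyl)methanone | O=C(c1ccccc1)c1c(OCOC)cc(OCOC)c(Br)c1OCOC
F3 | step 5 | [2,4,6-tris(methoxymethoxy)-3-(4,4,5,5-tetramethyl-1,3,2-dioxaborolan-2-yl)phenyl](phenyl)methanone | O=C(c1ccccc1)c1c(OCOC)cc(OCOC)c(B2OC(C)(C)C(C)(C)O2)c1OCOC
F4 | step 8 | [3-(4-hydroxy-2,2-dimethylcyclopentyl)-2,4,6-tris(methoxymethoxy)phenyl](phenyl)methanone, (1R) at the aryl-bearing carbon, carbinol epimers | OC1C[C@@H](c2c(OCOC)cc(OCOC)c(C(=O)c3ccccc3)c2OCOC)C(C)(C)C1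
F5 | step 8 | [3-(4-bromo-2,2-dimethylcyclopentyl)-2,4,6-tris(methoxymethoxy)phenyl](phenyl)methanone, (1R) at the aryl-bearing carbon, C–Br epimers | BrC1C[C@@H](c2c(OCOC)cc(OCOC)c(C(=O)c3ccccc3)c2OCOC)C(C)(C)C1
F6 | step 8 | {3-[(1R,4R)-2,2-dimethyl-4-(prop-1-en-2-yl)cyclopentyl]-2,4,6-tris(methoxymethoxy)phenyl}(phenyl)methanone | C=C(C)[C@@H]1C[C@@H](c2c(OCOC)cc(OCOC)c(C(=O)c3ccccc3)c2OCOC)C(C)(C)C1
F7 | step 7 | (4R)-4-[3-benzoyl-2,4,6-tris(tert-butyldimethylsilyloxy)phenyl]-3,3-dimethylcyclopentan-1-one | O=C1C[C@@H](c2c(O[Si](C)(C)C(C)(C)C)cc(O[Si](C)(C)C(C)(C)C)c(C(=O)c3ccccc3)c2O[Si](C)(C)C(C)(C)C)C(C)(C)C1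
F8 | step 7 | (1S,4R)-4-[3-benzoyl-2,4,6-tris(tert-butyldimethylsilyloxy)phenyl]-3,3-dimethyl-1-(prop-1-en-2-yl)cyclopentan-1-ol | C=C(C)[C@]1(O)C[C@@H](c2c(O[Si](C)(C)C(C)(C)C)cc(O[Si](C)(C)C(C)(C)C)c(C(=O)c3ccccc3)c2O[Si](C)(C)C(C)(C)C)C(C)(C)C1
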